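The earlier runs and the new flask stem from a simulated flask for an exercise; noise was put on by code.

A micromolar of X charged need not be a micromolar of X at work: 2 X can pair into Q, an off-cycle form.

| setting | summer | spring | flask |
|---|---|---|---|
| E | 0.033 M | 0.033 M | 0.033 M |
| X | 33 µM | 50 µM | 66 µM |
| remark | run made earlier | run made earlier |  |

- summer (time / s: G / %, E / %): 15.0: 3.6, 96.0; 30.0: 5.7, 93.0; 40.0: 6.9, 92.5; 60.0: 12.6, 90.1; 80.0: 13.4, 85.8
- spring (time / s: G / %, E / %): 10.0: 2.6, 96.5; 20.0: 6.4, 94.7; 40.0: 11.1, 89.4; 80.0: 17.1, 83.2

(standard deviation of a reading: 0.5 percentage points)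

* apparent order in X when 30% of the E are converted (percent change of the rate of making G for one percent more X charged)

- the numbers in the tables scatter by 0.5 percentage points (one standard deviation)
- candidate steps: 2 X <-> Q; E + X <-> X + G

I took the pairing to stay at balance, c_Q = K·c_X², and folded it into one number, the pairing number D = 2K·c(X charged), which says how far the charge lies above the level where pairing bites. With f the share of catalyst free as X:

f = 1/(1 + D·f)  and  n = 1/(2 − f)

At fixed conversion E and G are alike across these charges, so n is the order in X charged.

Adding E lost and G gained at 40.0 s and 80.0 s, spring over summer gives a ratio of conversions at equal times of 1.32, which I took as an approximate ratio of rates.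

n = ln(ratio)/ln(charge ratio) = 0.675
f = 0.519 near 40.6 µM, so D = 1.79 there

With a scatter of 0.5 percentage points, this is a rough reading. Scaled to the flask's charge, D = 2.91. Putting f back in round after round closes on f = 0.439, so my order is 0.641.

The forecast said 0.8, from 0.55 to 1, higher than mine, and that the order “should fall slightly at higher X”.

The flask gives 0.67, with 50.2% of its catalyst as X at 3.00 min; 1/(2 − f) then gives 0.668, and that share means D = 1.98, where my rough reading of the two runs had 2.91.

    2 X ⇌ Q, settled at all times (K = 15000 M⁻¹)
    E + X ⇌ X + G (K = 0.550, k = 111 M⁻¹ s⁻¹)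

In the flask at 2.00 min, the relaxation half-life of the E–G step, both ways together, is 1.12 min, shorter by a factor of 17.9 than the 20.0 min of the latest state. The flask holds E 74.8% and G 25.2% at 2.00 min, and E 64.5% and G 35.5% at 20.0 min.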